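**Plan**
Locants: the ring is C1–C6 (OH on C1 and C3, chain on C5) and the chain runs from C1' (benzylic) to C17' (methyl). The cuts are C2'–C3' first, then C10'–C11' and C9'–C10' (skipped diyne), C14'–C15' (epoxide opening) and C1'=C2' (methylenation of an aryl aldehyde).
Enabling feature: C1' and C2' are the only chain atoms that can be conjugated with the benzene ring. Raised to a vinyl group on C5 they form a styrene, the one terminal, ring-polarised alkene of the skeleton, so boron goes to C2' alone and C2'–B can be exchanged for C2'–C3'.
The event is a formal anti-Markovnikov hydroalkylation of a 5-vinylresorcinol ether by the complete C3'–C17' bromide. The vinyl oxidation level and the boron are helpers used up in the same flask, and the sensitive C8'=C9'–C10'H2–C11'=C12' unit and the free C16' carbinol never meet B–H, strong base or radicals.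
Forward order: C4 Grignard reagent plus (S)-propylene oxide gives the alkynol; a C7 alkynol plus CH2O gives the C8 dibromide; copper-mediated union gives the 1,4-diyne; Lindlar reduction gives the Z,Z-diene; then one-pot hydroboration/alkyl–alkyl Suzuki–Miyaura coupling and MOM removal. The ring is bought as 3,5-dihydroxybenzaldehyde.
Stereochemistry: C16' (S) comes from (S)-propylene oxide, whose C–O bond is never broken. Both Z alkenes come from syn semihydrogenation of the diyne.

Key step: step 9

**Step 1**
Reactants: 1 (4-bromobut-1-yn-1-yl)trimethylsilane; 2 (S)-propylene oxide ((2S)-2-methyloxirane)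
Product: 4 (2S)-7-(trimethylsilyl)hept-6-yn-2-ol, via Grignard reagent 3 (not isolated)
Conditions: 1, Mg, THF, rt → 40 °C; then CuI (10 mol %), 2, THF, −30 → 0 °C
Reagents that add atoms: none
Why: Copper-catalysed Grignard opening of a terminal epoxide (SN2 at the unsubstituted CH2) builds C14'–C15' without touching the C–O stereocentre, so the S configuration of 2 becomes that of C16', and the SiMe3 cap removes the acidic alkyne C–H that would quench 3.

**Step 2**
Reactants: 4 (2S)-7-(trimethylsilyl)hept-6-yn-2-ol
Product: 5 (2S)-hept-6-yn-2-ol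
Conditions: K2CO3 (0.2 equiv), MeOH, rt
Reagents that add atoms: none
Why: Carbonate-catalysed methanolysis of the C(sp)–Si bond (protodesilylation) is specific for the alkynylsilane and cannot affect the carbinol centre.

**Step 3**
Reactants: 6 hept-6-yn-1-ol
Product: 8 oct-2-yne-1,8-diol, via dilithium salt 7 (not isolated)
Conditions: n-BuLi (2.1 equiv), THF, −78 → 0 °C; (CH2O)n, −78 °C → rt; H2O quench
Reagents that add atoms: paraformaldehyde (as formaldehyde), C=O
Why: Acetylide hydroxymethylation: in the dianion only the carbon nucleophile adds irreversibly to formaldehyde, so C10' is installed without hydroxyl protection.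

**Step 4**
Reactants: 8 oct-2-yne-1,8-diol
Product: 9 1,8-dibromooct-2-yne
Conditions: CBr4 (2.3 equiv), PPh3 (2.3 equiv), CH2Cl2, 0 °C
Reagents that add atoms: carbon tetrabromide, BrC(Br)(Br)Br
Why: Twofold Appel reaction: both primary alkoxyphosphonium ions are displaced by bromide (SN2) under neutral conditions that leave the alkyne in place.

**Step 5**
Reactants: 5 (2S)-hept-6-yn-2-ol; 9 1,8-dibromooct-2-yne
Product: 11 (2S)-15-bromopentadeca-6,9-diyn-2-ol, via copper acetylide 10 (not isolated)
Conditions: CuBr (1.0 equiv), n-Bu4NBr (1.0 equiv), K2CO3 (1.5 equiv), DMF, 0 °C → rt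
Reagents that add atoms: none
Why: Copper(I)-mediated acetylide–propargyl halide coupling: the soft copper acetylide displaces only the activated propargylic bromide (C10'–C11'), the unactivated primary C–Br and the free carbinol are spectators, and the all-bromide medium excludes halide exchange at C3'.

**Step 6**
Reactants: 11 (2S)-15-bromopentadeca-6,9-diyn-2-ol
Product: 12 (2S,6Z,9Z)-15-bromopentadeca-6,9-dien-2-ol
Conditions: H2 (1 atm), Lindlar catalyst (Pd/CaCO3, Pb-poisoned), quinoline, EtOAc, 0 °C → rt, stopped after uptake of 2 equiv H2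
Reagents that add atoms: none
Why: Lindlar semihydrogenation delivers H2 syn to each alkyne on the poisoned palladium surface, which sets both Z double bonds, while the alkyl C–Br bond and the carbinol are inert.

**Step 7**
Reactants: 13 3,5-dihydroxybenzaldehyde
Product: 14 3,5-bis(methoxymethoxy)benzaldehyde
Conditions: MOMCl (2.5 equiv), i-Pr2NEt (3 equiv), CH2Cl2, 0 °C → rt
Reagents that add atoms: chloromethyl methyl ether, COCCl
Why: Base-mediated O-alkylation of both phenols with the reactive α-chloro ether gives acetal-type ethers that are inert to ylide, borane, palladium and phosphate base yet acid-labile.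

**Step 8**
Reactants: 14 3,5-bis(methoxymethoxy)benzaldehyde
Product: 15 1-ethenyl-3,5-bis(methoxymethoxy)benzene
Conditions: Ph3PCH3Br (1.3 equiv), KOt-Bu (1.25 equiv), THF, 0 °C → rt
Reagents that add atoms: methyltriphenylphosphonium bromide, C[P+](c1ccccc1)(c1ccccc1)c1ccccc1.[Br-]
Why: Wittig methylenation with the non-stabilised ylide converts the non-enolisable aryl aldehyde into the styrene (C1'=C2') that the key step needs.

**Step 9**
Reactants: 15 1-ethenyl-3,5-bis(methoxymethoxy)benzene; 12 (2S,6Z,9Z)-15-bromopentadeca-6,9-dien-2-ol
Product: 17 (2S,6Z,9Z)-17-[3,5-bis(methoxymethoxy)phenyl]heptadeca-6,9-dien-2-ol, via B-alkyl-9-BBN 16 (not isolated)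
Conditions: 15 (1.4 equiv), 9-BBN-H (1.3 equiv), THF, 0 °C → rt; then 12 (1.0 equiv), Pd(OAc)2 (4 mol %), PCy3 (8 mol %), K3PO4·H2O (1.5 equiv), THF, rt
Reagents that add atoms: none
Why: 9-BBN-H adds syn across the vinyl group through a four-centre transition state with boron on the unhindered, ring-remote C2' (anti-Markovnikov hydroboration), and because the borane is the limiting reagent no B–H is left when 12 enters the flask. The electron-rich Pd(0)/PCy3 complex then inserts into the primary C3'–Br bond by an SN2-type oxidative addition, the hydroxide-activated borate of 16 hands over its primary CH2 group in preference to the bicyclic secondary B–C bonds, and reductive elimination forges C2'–C3'. The closest known reaction type is the room-temperature alkyl–alkyl (B-alkyl) Suzuki–Miyaura coupling of unactivated, β-hydrogen-bearing primary alkyl bromides under bulky trialkylphosphine ligation. No ring is closed and no stereocentre is made, so C16' and both Z alkenes are spectators. The step needs regioselectivity (C2' against C1'), secured by the conjugation of the vinyl group with the ring together with the bulk of 9-BBN, and chemoselectivity for coupling over β-hydride elimination and over any reaction at the 1,4-diene, secured by the ligand, the mild hydrated phosphate base, the absence of radicals and the five-CH2 spacer that keeps C8'=C9' away from palladium.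

**Step 10**
Reactants: 17 (2S,6Z,9Z)-17-[3,5-bis(methoxymethoxy)phenyl]heptadeca-6,9-dien-2-ol
Product: 18 hansfordiol D (5-[(8Z,11Z,16S)-16-hydroxyheptadeca-8,11-dien-1-yl]benzene-1,3-diol)
Conditions: conc. HCl (cat.), MeOH, 40 °C
Reagents that add atoms: none
Why: Acid-catalysed transacetalisation to methanol removes both aryl MOM groups via the oxocarbenium ion under conditions mild enough for isolated Z alkenes and the secondary carbinol.

**Compound list**
1 | (4-bromobut-1-yn-1-yl)trimethylsilane | C[Si](C)(C)C#CCCBr | starting material
2 | (S)-propylene oxide ((2S)-2-methyloxirane) | C[C@H]1CO1 | starting material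
3 | [4-(trimethylsilyl)but-3-yn-1-yl]magnesium bromide | C[Si](C)(C)C#CCC[Mg]Br | intermediate
4 | (2S)-7-(trimethylsilyl)hept-6-yn-2-ol | C[C@H](O)CCCC#C[Si](C)(C)C | intermediate
5 | (2S)-hept-6-yn-2-ol | C[C@H](O)CCCC#C | intermediate
6 | hept-6-yn-1-ol | OCCCCCC#C | starting material
7 | lithium 7-lithiohept-6-yn-1-olate | [Li]OCCCCCC#C[Li] | intermediate
8 | oct-2-yne-1,8-diol | OCC#CCCCCCO | intermediate
9 | 1,8-dibromooct-2-yne | BrCC#CCCCCCBr | intermediate
10 | [(6S)-6-hydroxyhept-1-yn-1-yl]copper(I) | C[C@H](O)CCCC#C[Cu] | intermediate
11 | (2S)-15-bromopentadeca-6,9-diyn-2-ol | C[C@H](O)CCCC#CCC#CCCCCCBr | intermediate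
12 | (2S,6Z,9Z)-15-bromopentadeca-6,9-dien-2-ol | C[C@H](O)CCC/C=C\C/C=C\CCCCCBr | intermediate
13 | 3,5-dihydroxybenzaldehyde | O=Cc1cc(O)cc(O)c1 | starting material
14 | 3,5-bis(methoxymethoxy)benzaldehyde | O=Cc1cc(OCOC)cc(OCOC)c1 | intermediate
15 | 1-ethenyl-3,5-bis(methoxymethoxy)benzene | C=Cc1cc(OCOC)cc(OCOC)c1 | intermediate
16 | 9-{2-[3,5-bis(methoxymethoxy)phenyl]ethyl}-9-borabicyclo[3.3.1]nonane | COCOc1cc(CCB2C3CCCC2CCC3)cc(OCOC)c1 | intermediate
17 | (2S,6Z,9Z)-17-[3,5-bis(methoxymethoxy)phenyl]heptadeca-6,9-dien-2-ol | C[C@H](O)CCC/C=C\C/C=C\CCCCCCCc1cc(OCOC)cc(OCOC)c1 | intermediate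
18 | hansfordiol D (5-[(8Z,11Z,16S)-16-hydroxyheptadeca-8,11-dien-1-yl]benzene-1,3-diol) | C[C@H](O)CCC/C=C\C/C=C\CCCCCCCc1cc(O)cc(O)c1 | target

Total step count: 10.
Longest linear sequence: 6 steps (1 → 2 → 5 → 6 → 9 → 10). The arm 3 → 4 → 5 → 6 → 9 → 10 is equally long.

**Steps most likely to fail**

1. **Step 9.** Oxidative addition to the unactivated C–Br bond may be slow. β-Hydride elimination from either alkylpalladium species may then outrun transmetalation, and the palladium hydride so formed may move the 1,4-diene into conjugation.
   Fallback (from 15, back at 17): the carrier of the C2' nucleophile is changed from boron/palladium to magnesium/copper.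
   - Borane 16, made from 15 as before, is oxidised (NaBO3·4H2O, THF–H2O) to 2-[3,5-bis(methoxymethoxy)phenyl]ethan-1-ol F1.
   - An Appel reaction gives 1-(2-bromoethyl)-3,5-bis(methoxymethoxy)benzene F2.
   - Magnesium in THF gives {2-[3,5-bis(methoxymethoxy)phenyl]ethyl}magnesium bromide F3.
   - F3 (2.2 equiv, the first of which deprotonates the carbinol of 12) is coupled with 12 under Li2CuCl4 catalysis (THF–NMP, −10 °C → rt), which should give 17 after aqueous work-up.

2. **Step 6.** Hydrogen uptake may not stop cleanly at the diene stage. This would mean over-reduction of one alkene, an enyne left by incomplete reduction, or partial Z to E drift on the catalyst, and such products are hard to separate.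
   Fallback (from 11, back at 12): catalytic hydrogenation is replaced by stoichiometric syn hydrometalation, which cannot over-reduce.
   - Dicyclohexylborane (3.3 equiv, THF, 0 °C) borylates the hydroxyl group and monohydroborates both alkynes. This gives (2S,6Z,9Z)-15-bromo-6,10-bis(dicyclohexylboranyl)pentadeca-6,9-dien-2-yl dicyclohexylborinate F4, drawn with boron on C6 and C10; its regioisomers converge in the next operation.
   - Protonolysis with acetic acid proceeds with retention and should give 12.

3. **Step 5.** The carbonate base may isomerise the doubly propargylic CH2 of the product to an allene, and the remote primary C–Br bond may be attacked slowly in DMF.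
   Fallback (from 5 and 6, back at 11): the propargylic halide is moved to the carbinol half, so that no alkyl bromide is present in the copper step, and C3'–Br is made afterwards.
   - Compound 5 is doubly deprotonated (n-BuLi) to lithium (2S)-7-lithiohept-6-yn-2-olate F5.
   - Paraformaldehyde then gives (7S)-oct-2-yne-1,7-diol F6.
   - One equivalent of CBr4/PPh3 at −30 °C brominates the primary propargylic carbinol to (2S)-8-bromooct-6-yn-2-ol F7.
   - CuI/NaI/Cs2CO3 in DMF joins F7 to the free alkynol 6 to give (14S)-pentadeca-6,9-diyne-1,14-diol F8.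
   - A second Appel reaction, selective for the primary carbinol, returns to 11.

**Further compounds**
F1 | step 9 | 2-[3,5-bis(methoxymethoxy)phenyl]ethan-1-ol | OCCc1cc(OCOC)cc(OCOC)c1
F2 | step 9 | 1-(2-bromoethyl)-3,5-bis(methoxymethoxy)benzene | BrCCc1cc(OCOC)cc(OCOC)c1
F3 | step 9 | {2-[3,5-bis(methoxymethoxy)phenyl]ethyl}magnesium bromide | Br[Mg]CCc1cc(OCOC)cc(OCOC)c1
F4 | step 6 | (2S,6Z,9Z)-15-bromo-6,10-bis(dicyclohexylboranyl)pentadeca-6,9-dien-2-yl dicyclohexylborinate | C[C@H](OB(C1CCCCC1)C1CCCCC1)CCC/C(B(C1CCCCC1)C1CCCCC1)=C\C/C=C(\CCCCCBr)B(C1CCCCC1)C1CCCCC1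
F5 | step 5 | lithium (2S)-7-lithiohept-6-yn-2-olate | C[C@H](O[Li])CCCC#C[Li]
F6 | step 5 | (7S)-oct-2-yne-1,7-diol | C[C@H](O)CCCC#CCO
F7 | step 5 | (2S)-8-bromooct-6-yn-2-ol | C[C@H](O)CCCC#CCBr
F8 | step 5 | (14S)-pentadeca-6,9-diyne-1,14-diol | C[C@H](O)CCCC#CCC#CCCCCCO
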